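**Plan**

- Numbering: linker C1(=CH2)–C2–C3H2; ring A = C4 (on C3), C5 (isopropenyl), C9, C10, C11 (C(CH3)OH), C12 (CHOH); ring B = C13 (on C2), C14, C15, C16 (C(CH3)OH), C17 (CHBr), C18.
- Enabling feature: with C12 taken back to the ketone, ring A is a 2-hydroxy-2-methylcyclohexanone (C11 carbinol beside C12 carbonyl). That is the acyloin ring-enlargement product of a 1-acetylcyclopentanol built on C12, C4, C5, C9, C10, so the retrosynthesis cuts C10–C11 and restores C10–C12.
- Further cuts: C11–C12 (acetyl anion equivalent onto a cyclopentanone), C3–C4 (enolate alkylation by a ring B allylic iodide), C5–isopropenyl (conjugate addition to cyclopentenone); in ring B, C16–CH3 (methyl addition to an α-bromoketone) and C17–Br (SN2), back to (+)-cis-limonene oxide.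
- Forward order: ring B is taken ready-made from the terpene and trimmed to the allylic iodide (steps 1–9); the cyclopentane comes from cyclopentenone (step 10); the chain is joined at C3–C4 (step 11); ring A arises last from the five-membered ring by one-carbon enlargement (step 13), then reduction and desilylation.
- Stereochemistry: C13 from (R)-limonene; C17 by inversion of the epoxide-derived C–O bond; C16 by addition anti to bromine; C5 by ligand-controlled conjugate addition; C4 by alkylation trans to C5; C11 relayed through the aluminium chelate from C12 of the cyclopentanol (set anti to the C4 branch); C12 by axial hydride delivery.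

Key step: step 13

Assumption: (+)-cis-limonene oxide is bought as the single cis isomer (otherwise it is freed from the commercial cis/trans mixture by selective aminolysis of the trans isomer); the atom numbers C1–C18 of the plan are used throughout.

**Route**

Step 1
Reactants: 1 (+)-cis-limonene oxide, (1R,2S,4R)-1-methyl-4-(prop-1-en-2-yl)-7-oxabicyclo[4.1.0]heptane
Product: 2 (1S,5R)-2-methylidene-5-(prop-1-en-2-yl)cyclohexan-1-ol
Conditions: LiN(i-Pr)2, Et2O, 0 °C → reflux; H2O
Reagents that add atoms: none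
Why: Base-promoted isomerization of an epoxide to an allylic alcohol, in which the lithium amide should remove a proton of the methyl group so that the exocyclic alkene forms and the C–O bond at the future C17 keeps its configuration (oxygen trans to the isopropenyl group).

Step 2
Reactants: 2 (1S,5R)-2-methylidene-5-(prop-1-en-2-yl)cyclohexan-1-ol
Product: 3 (3S,4S,6R)-6-(prop-1-en-2-yl)-1-oxaspiro[2.5]octan-4-ol
Conditions: VO(acac)2 (2 mol %), t-BuOOH, CH2Cl2, 0 °C → rt
Reagents that add atoms: tert-butyl hydroperoxide, CC(C)(C)OO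
Why: Hydroxyl-directed vanadium-catalysed epoxidation should deliver oxygen from the bound allylic alkoxide to the neighbouring exocyclic alkene only, syn to the hydroxyl, and leave the isopropenyl group untouched; the spiro centre is destroyed in step 4.

Step 3
Reactants: 3 (3S,4S,6R)-6-(prop-1-en-2-yl)-1-oxaspiro[2.5]octan-4-ol
Product: 4 (3S,4S,6R)-6-(prop-1-en-2-yl)-1-oxaspiro[2.5]octan-4-yl methanesulfonate
Conditions: MsCl, Et3N, CH2Cl2, 0 °C
Reagents that add atoms: methanesulfonyl chloride, CS(=O)(=O)Cl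
Why: Mesylation of the secondary alcohol should install the leaving group with retention, axial and trans to the isopropenyl group, and mask this oxygen before the glycol cleavage.

Step 4
Reactants: 4 (3S,4S,6R)-6-(prop-1-en-2-yl)-1-oxaspiro[2.5]octan-4-yl methanesulfonate
Product: 6 (1S,5R)-2-oxo-5-(prop-1-en-2-yl)cyclohexyl methanesulfonate, via diol 5 (not isolated)
Conditions: H5IO6, THF/H2O, 0 °C → rt
Reagents that add atoms: none
Why: Periodic acid cleavage of a terminal epoxide, in which acid hydrolysis to the 1,2-diol is followed by Malaprade glycol cleavage, should excise the exocyclic carbon as formaldehyde and leave the ring ketone without touching the isopropenyl group or the α-sulfonate.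

Step 5
Reactants: 6 (1S,5R)-2-oxo-5-(prop-1-en-2-yl)cyclohexyl methanesulfonate
Product: 7 (2R,4R)-2-bromo-4-(prop-1-en-2-yl)cyclohexan-1-one
Conditions: LiBr, acetone, rt
Reagents that add atoms: lithium bromide, [Li+].[Br-]
Why: SN2 displacement of the axial α-keto sulfonate by bromide, accelerated by the adjacent carbonyl, should invert C17 so that bromine ends equatorial and cis to the isopropenyl group.

Step 6
Reactants: 7 (2R,4R)-2-bromo-4-(prop-1-en-2-yl)cyclohexan-1-one
Product: 8 (1S,2R,4R)-2-bromo-1-methyl-4-(prop-1-en-2-yl)cyclohexan-1-ol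
Conditions: MeMgBr, Et2O/CH2Cl2, −78 °C; H2O at −78 °C
Reagents that add atoms: methylmagnesium bromide, C[Mg]Br
Why: Grignard 1,2-addition to an α-bromoketone under polar Felkin–Anh (Cornforth) control should bring the methyl group in anti to the C–Br bond, which sets C16 with its hydroxyl cis to bromine (cis bromohydrin, hydroxyl axial, methyl equatorial).

Step 7
Reactants: 8 (1S,2R,4R)-2-bromo-1-methyl-4-(prop-1-en-2-yl)cyclohexan-1-ol
Product: 9 triethyl{[(1S,2R,4R)-2-bromo-1-methyl-4-(prop-1-en-2-yl)cyclohexyl]oxy}silane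
Conditions: Et3SiOTf, 2,6-lutidine, CH2Cl2, −78 → 0 °C
Reagents that add atoms: triethylsilyl trifluoromethanesulfonate, CC[Si](CC)(CC)OS(=O)(=O)C(F)(F)F
Why: Silylation of the hindered tertiary alcohol with the silyl triflate and a hindered pyridine base should protect it for the enolate and organolithium steps without touching a stereocentre.

Step 8
Reactants: 9 triethyl{[(1S,2R,4R)-2-bromo-1-methyl-4-(prop-1-en-2-yl)cyclohexyl]oxy}silane
Product: 10 {[(1S,2R,4R)-2-bromo-4-(3-chloroprop-1-en-2-yl)-1-methylcyclohexyl]oxy}triethylsilane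
Conditions: Ca(OCl)2, CO2 (solid), CH2Cl2/H2O, 0 °C
Reagents that add atoms: calcium hypochlorite, [Ca+2].[O-]Cl.[O-]Cl
Why: Ene-type allylic chlorination of the 1,1-disubstituted alkene by hypochlorous acid should place chlorine on the terminal carbon with loss of a methyl proton, which gives the 2-substituted allyl chloride with C1, C2 and C3 of the linker in place.

Step 9
Reactants: 10 {[(1S,2R,4R)-2-bromo-4-(3-chloroprop-1-en-2-yl)-1-methylcyclohexyl]oxy}triethylsilane
Product: 11 {[(1S,2R,4R)-2-bromo-4-(3-iodoprop-1-en-2-yl)-1-methylcyclohexyl]oxy}triethylsilane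
Conditions: NaI, acetone, rt, dark
Reagents that add atoms: sodium iodide, [Na+].[I-]
Why: Finkelstein exchange at the primary allylic carbon should give the more reactive iodide, while the hindered secondary ring bromide does not exchange.

Step 10
Reactants: 12 cyclopent-2-en-1-one; 13 isopropenylmagnesium bromide
Product: 15 trimethyl{[(3S)-3-(prop-1-en-2-yl)cyclopent-1-en-1-yl]oxy}silane, via magnesium enolate 14 (not isolated)
Conditions: CuBr·SMe2 (5 mol %), 1-[2-(diphenylphosphino)ferrocenyl]ethyldicyclohexylphosphine (Josiphos, 6 mol %), t-BuOMe, −78 °C; then Me3SiCl, Et3N, −78 → 0 °C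
Reagents that add atoms: chlorotrimethylsilane, C[Si](C)(C)Cl
Why: Copper-catalysed asymmetric conjugate addition of a Grignard reagent to a cyclic enone, in which the chiral ferrocenyl diphosphine–copper complex selects the enone face and sets C5 as S (the ligand antipode is chosen for this sense), followed by O-silylation that fixes the regiodefined enolate.

Step 11
Reactants: 15 trimethyl{[(3S)-3-(prop-1-en-2-yl)cyclopent-1-en-1-yl]oxy}silane; 11 {[(1S,2R,4R)-2-bromo-4-(3-iodoprop-1-en-2-yl)-1-methylcyclohexyl]oxy}triethylsilane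
Product: 17 (2R,3S)-2-{2-[(1R,3R,4S)-3-bromo-4-methyl-4-(triethylsilyloxy)cyclohexyl]prop-2-en-1-yl}-3-(prop-1-en-2-yl)cyclopentan-1-one, via lithium enolate 16 (not isolated)
Conditions: MeLi, THF, 0 °C; then HMPA, 11, −78 → −30 °C
Reagents that add atoms: none
Why: Regiospecific generation of the lithium enolate from the silyl enol ether and its C-alkylation by the allylic iodide should form C3–C4, the electrophile entering anti to the adjacent isopropenyl group to give the trans 2,3-disubstituted cyclopentanone (C4 R).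

Step 12
Reactants: 17 (2R,3S)-2-{2-[(1R,3R,4S)-3-bromo-4-methyl-4-(triethylsilyloxy)cyclohexyl]prop-2-en-1-yl}-3-(prop-1-en-2-yl)cyclopentan-1-one; 18 ethyl vinyl ether
Product: 21 1-[(1S,2R,3S)-2-{2-[(1R,3R,4S)-3-bromo-4-methyl-4-(triethylsilyloxy)cyclohexyl]prop-2-en-1-yl}-1-hydroxy-3-(prop-1-en-2-yl)cyclopentyl]ethan-1-one, via 1-ethoxyvinyllithium 19 (not isolated), via ethoxyvinyl carbinol 20 (not isolated)
Conditions: 18, t-BuLi, THF, −78 → 0 °C; 17, −78 °C; then 0.5 M HCl, THF, 0 °C
Reagents that add atoms: water, O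
Why: 1,2-Addition of an acyl anion equivalent (1-ethoxyvinyllithium) from the face anti to the C4 branch should set C12 with the two-carbon unit trans to that branch, and mild acid hydrolysis of the enol ether then releases the methyl ketone while the tertiary silyl ether survives.

Step 13
Reactants: 21 1-[(1S,2R,3S)-2-{2-[(1R,3R,4S)-3-bromo-4-methyl-4-(triethylsilyloxy)cyclohexyl]prop-2-en-1-yl}-1-hydroxy-3-(prop-1-en-2-yl)cyclopentyl]ethan-1-one
Product: 22 (2S,5S,6R)-6-{2-[(1R,3R,4S)-3-bromo-4-methyl-4-(triethylsilyloxy)cyclohexyl]prop-2-en-1-yl}-2-hydroxy-2-methyl-5-(prop-1-en-2-yl)cyclohexan-1-one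
Conditions: Al(Ot-Bu)3 (30 mol %), toluene, 90 °C
Reagents that add atoms: none
Why: Acyloin (α-ketol) rearrangement: aluminium binds the C12 alkoxide and the acetyl oxygen in a five-membered chelate, and the ring methylene C10 shifts with its bonding pair from C12 to the acetyl carbon C11 while C12 becomes the ketone, as in the Lewis-acid D-homoannulation of 17-hydroxy-20-oxo steroids and the ring enlargement of 1-acylcycloalkanols. Ring A is closed not by a cyclization but by this suprafacial 1,2-shift, which forms C10–C11, breaks C10–C12 and enlarges the cyclopentane by one carbon, driven by the more stable six-membered ketol. The new stereocentre C11 is set by the chelate: with the two oxygens syn-periplanar and the acetyl group on the face opposite to the C4 branch, C10 attacks the carbonyl face that leaves the C11 hydroxyl on the side of the C4 branch and the methyl on the other (2S). The step needs migration of C10 and not of the more substituted C4; the unbranched methylene is the group that moves in the steroid precedent, and because the shift is reversible the less congested ketol, with the carbonyl beside C4, should also be the thermodynamic product. C5 is untouched, and C4, now α to the ketone, sits in its stable equatorial arrangement trans to C5.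

Step 14
Reactants: 22 (2S,5S,6R)-6-{2-[(1R,3R,4S)-3-bromo-4-methyl-4-(triethylsilyloxy)cyclohexyl]prop-2-en-1-yl}-2-hydroxy-2-methyl-5-(prop-1-en-2-yl)cyclohexan-1-one
Product: 23 (1S,2S,3R,4S)-3-{2-[(1R,3R,4S)-3-bromo-4-methyl-4-(triethylsilyloxy)cyclohexyl]prop-2-en-1-yl}-1-methyl-4-(prop-1-en-2-yl)cyclohexane-1,2-diol
Conditions: NaBH4, MeOH, −20 °C
Reagents that add atoms: none
Why: Borohydride reduction of the cyclohexanone by axial attack, on the face away from the axial C11 methyl group, should give the equatorial C12 alcohol trans to the C11 hydroxyl (C12 S).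

Step 15
Reactants: 23 (1S,2S,3R,4S)-3-{2-[(1R,3R,4S)-3-bromo-4-methyl-4-(triethylsilyloxy)cyclohexyl]prop-2-en-1-yl}-1-methyl-4-(prop-1-en-2-yl)cyclohexane-1,2-diol
Product: 24 (1S,2S,3R,4S)-3-{2-[(1R,3R,4S)-3-bromo-4-hydroxy-4-methylcyclohexyl]prop-2-en-1-yl}-1-methyl-4-(prop-1-en-2-yl)cyclohexane-1,2-diol
Conditions: HF·pyridine, pyridine, THF, 0 °C → rt
Reagents that add atoms: none
Why: Fluoride-mediated cleavage of the triethylsilyl ether should free the tertiary alcohol of ring B without affecting the secondary bromide, the diol or the two alkenes.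

**Compound list**

1 | (+)-cis-limonene oxide, (1R,2S,4R)-1-methyl-4-(prop-1-en-2-yl)-7-oxabicyclo[4.1.0]heptane | CC(=C)[C@@H]1CC[C@@]2(C)O[C@H]2C1 | starting material
2 | (1S,5R)-2-methylidene-5-(prop-1-en-2-yl)cyclohexan-1-ol | CC(=C)[C@@H]1CCC(=C)[C@@H](O)C1 | intermediate
3 | (3S,4S,6R)-6-(prop-1-en-2-yl)-1-oxaspiro[2.5]octan-4-ol | CC(=C)[C@@H]1CC[C@]2(CO2)[C@@H](O)C1 | intermediate
4 | (3S,4S,6R)-6-(prop-1-en-2-yl)-1-oxaspiro[2.5]octan-4-yl methanesulfonate | CC(=C)[C@@H]1CC[C@]2(CO2)[C@@H](OS(C)(=O)=O)C1 | intermediate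
5 | (1S,2S,5R)-2-hydroxy-2-(hydroxymethyl)-5-(prop-1-en-2-yl)cyclohexyl methanesulfonate (drawn for water attack at the CH2 terminus; the carbinol centre becomes the carbonyl) | CC(=C)[C@@H]1CC[C@](O)(CO)[C@@H](OS(C)(=O)=O)C1 | intermediate
6 | (1S,5R)-2-oxo-5-(prop-1-en-2-yl)cyclohexyl methanesulfonate | CC(=C)[C@@H]1CCC(=O)[C@@H](OS(C)(=O)=O)C1 | intermediate
7 | (2R,4R)-2-bromo-4-(prop-1-en-2-yl)cyclohexan-1-one | CC(=C)[C@@H]1CCC(=O)[C@H](Br)C1 | intermediate
8 | (1S,2R,4R)-2-bromo-1-methyl-4-(prop-1-en-2-yl)cyclohexan-1-ol | CC(=C)[C@@H]1CC[C@](C)(O)[C@H](Br)C1 | intermediate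
9 | triethyl{[(1S,2R,4R)-2-bromo-1-methyl-4-(prop-1-en-2-yl)cyclohexyl]oxy}silane | CC(=C)[C@@H]1CC[C@](C)(O[Si](CC)(CC)CC)[C@H](Br)C1 | intermediate
10 | {[(1S,2R,4R)-2-bromo-4-(3-chloroprop-1-en-2-yl)-1-methylcyclohexyl]oxy}triethylsilane | ClCC(=C)[C@@H]1CC[C@](C)(O[Si](CC)(CC)CC)[C@H](Br)C1 | intermediate
11 | {[(1S,2R,4R)-2-bromo-4-(3-iodoprop-1-en-2-yl)-1-methylcyclohexyl]oxy}triethylsilane | ICC(=C)[C@@H]1CC[C@](C)(O[Si](CC)(CC)CC)[C@H](Br)C1 | intermediate
12 | cyclopent-2-en-1-one | O=C1C=CCC1 | starting material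
13 | isopropenylmagnesium bromide | CC(=C)[Mg]Br | starting material
14 | bromomagnesium (3S)-3-(prop-1-en-2-yl)cyclopent-1-en-1-olate | Br[Mg]OC1=C[C@@H](C(C)=C)CC1 | intermediate
15 | trimethyl{[(3S)-3-(prop-1-en-2-yl)cyclopent-1-en-1-yl]oxy}silane | C[Si](C)(C)OC1=C[C@@H](C(C)=C)CC1 | intermediate
16 | lithium (3S)-3-(prop-1-en-2-yl)cyclopent-1-en-1-olate | [Li]OC1=C[C@@H](C(C)=C)CC1 | intermediate
17 | (2R,3S)-2-{2-[(1R,3R,4S)-3-bromo-4-methyl-4-(triethylsilyloxy)cyclohexyl]prop-2-en-1-yl}-3-(prop-1-en-2-yl)cyclopentan-1-one | C=C(C[C@@H]1[C@@H](C(=C)C)CCC1=O)[C@@H]1CC[C@](C)(O[Si](CC)(CC)CC)[C@H](Br)C1 | intermediate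
18 | ethyl vinyl ether (ethoxyethene) | C=COCC | starting material
19 | 1-ethoxyvinyllithium | [Li]C(=C)OCC | intermediate
20 | (1S,2R,3S)-2-{2-[(1R,3R,4S)-3-bromo-4-methyl-4-(triethylsilyloxy)cyclohexyl]prop-2-en-1-yl}-1-(1-ethoxyethenyl)-3-(prop-1-en-2-yl)cyclopentan-1-ol | CCOC(=C)[C@]1(O)CC[C@H](C(C)=C)[C@H]1CC(=C)[C@@H]1CC[C@](C)(O[Si](CC)(CC)CC)[C@H](Br)C1 | intermediate
21 | 1-[(1S,2R,3S)-2-{2-[(1R,3R,4S)-3-bromo-4-methyl-4-(triethylsilyloxy)cyclohexyl]prop-2-en-1-yl}-1-hydroxy-3-(prop-1-en-2-yl)cyclopentyl]ethan-1-one | CC(=O)[C@]1(O)CC[C@H](C(C)=C)[C@H]1CC(=C)[C@@H]1CC[C@](C)(O[Si](CC)(CC)CC)[C@H](Br)C1 | intermediate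
22 | (2S,5S,6R)-6-{2-[(1R,3R,4S)-3-bromo-4-methyl-4-(triethylsilyloxy)cyclohexyl]prop-2-en-1-yl}-2-hydroxy-2-methyl-5-(prop-1-en-2-yl)cyclohexan-1-one | C=C(C[C@@H]1[C@@H](C(=C)C)CC[C@](C)(O)C1=O)[C@@H]1CC[C@](C)(O[Si](CC)(CC)CC)[C@H](Br)C1 | intermediate
23 | (1S,2S,3R,4S)-3-{2-[(1R,3R,4S)-3-bromo-4-methyl-4-(triethylsilyloxy)cyclohexyl]prop-2-en-1-yl}-1-methyl-4-(prop-1-en-2-yl)cyclohexane-1,2-diol | C=C(C[C@@H]1[C@@H](C(=C)C)CC[C@](C)(O)[C@H]1O)[C@@H]1CC[C@](C)(O[Si](CC)(CC)CC)[C@H](Br)C1 | intermediate
24 | (1S,2S,3R,4S)-3-{2-[(1R,3R,4S)-3-bromo-4-hydroxy-4-methylcyclohexyl]prop-2-en-1-yl}-1-methyl-4-(prop-1-en-2-yl)cyclohexane-1,2-diol | C=C(C[C@@H]1[C@@H](C(=C)C)CC[C@](C)(O)[C@H]1O)[C@@H]1CC[C@](C)(O)[C@H](Br)C1 | target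

**Step count**

Total: 15 steps. Longest linear sequence: 14 steps (steps 1–9 and 11–15, from 1).

**Steps most likely to fail**

First, step 10. The copper–diphosphine catalyst may discriminate poorly between the enone faces when the nucleophile is an alkenyl Grignard reagent and the enone is the small cyclopentenone, and direct 1,2-addition may compete. The fallback replaces catalyst control by separation of diastereomers. It sets out from 12 and 13: ligand-free conjugate addition (CuI 10 mol %, Me3SiCl, THF, −78 °C) gives the racemic silyl enol ether trimethyl{[3-(prop-1-en-2-yl)cyclopent-1-en-1-yl]oxy}silane F1. MeLi and then iodide 11, as in step 11, give 17 together with (2S,3R)-2-{2-[(1R,3R,4S)-3-bromo-4-methyl-4-(triethylsilyloxy)cyclohexyl]prop-2-en-1-yl}-3-(prop-1-en-2-yl)cyclopentan-1-one F2. Because ring B is a single enantiomer the two are diastereomers and are parted by chromatography; the route is rejoined at 17.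

Second, step 13. The branched carbon C4 may migrate in competition with C10, or the shift may run outside the chelate and lose the C11 configuration. The fallback makes the ring A ketol from the chiral pool without a shift. It sets out from iodide 11 and commercial (S)-(+)-carvone, whose ring already holds C11 with its methyl group and C5 with the isopropenyl group. Nucleophilic epoxidation (H2O2, NaOH, MeOH) gives the epoxide trans to the isopropenyl group, (1S,4S,6S)-1-methyl-4-(prop-1-en-2-yl)-7-oxabicyclo[4.1.0]heptan-2-one F3. LiAlH4 reduces the ketone and opens the epoxide at its secondary carbon to give (1S,2R,4S)-1-methyl-4-(prop-1-en-2-yl)cyclohexane-1,2-diol F4 (the configuration of the secondary carbinol is of no consequence). Oxidation of the secondary alcohol (SO3·pyridine, DMSO, Et3N) gives (2S,5S)-2-hydroxy-2-methyl-5-(prop-1-en-2-yl)cyclohexan-1-one F5, in which the C11 hydroxyl is already trans to the isopropenyl group. Its dianion (LiN(i-Pr)2, 2.2 equiv, THF/HMPA) is alkylated by 11 at C4, the only enolizable position, trans to the isopropenyl group; the route is rejoined at 22.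

Third, step 12. The basic vinyllithium reagent may deprotonate the hindered, enolizable ketone in place of adding to it, and the facial selectivity at C12 may be incomplete. The fallback replaces alkoxyvinyl addition and hydrolysis by vinylation and oxidation. It sets out from 17: vinylmagnesium bromide with CeCl3 (THF, −78 °C), a smaller and less basic nucleophile, should add anti to the C4 branch to give (1R,2R,3S)-2-{2-[(1R,3R,4S)-3-bromo-4-methyl-4-(triethylsilyloxy)cyclohexyl]prop-2-en-1-yl}-1-ethenyl-3-(prop-1-en-2-yl)cyclopentan-1-ol F6. Tsuji–Wacker oxidation (PdCl2 10 mol %, CuCl, O2, DMF/H2O) should convert the monosubstituted vinyl group, and not the 1,1-disubstituted alkenes, into the methyl ketone; the route is rejoined at 21.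

Further compounds
F1 | step 10 | trimethyl{[3-(prop-1-en-2-yl)cyclopent-1-en-1-yl]oxy}silane (racemic) | C[Si](C)(C)OC1=CC(C(C)=C)CC1
F2 | step 10 | (2S,3R)-2-{2-[(1R,3R,4S)-3-bromo-4-methyl-4-(triethylsilyloxy)cyclohexyl]prop-2-en-1-yl}-3-(prop-1-en-2-yl)cyclopentan-1-one | C=C(C[C@H]1[C@H](C(=C)C)CCC1=O)[C@@H]1CC[C@](C)(O[Si](CC)(CC)CC)[C@H](Br)C1
F3 | step 13 | (1S,4S,6S)-1-methyl-4-(prop-1-en-2-yl)-7-oxabicyclo[4.1.0]heptan-2-one | C=C(C)[C@H]1C[C@@H]2O[C@]2(C)C(=O)C1
F4 | step 13 | (1S,2R,4S)-1-methyl-4-(prop-1-en-2-yl)cyclohexane-1,2-diol | C=C(C)[C@H]1CC[C@](C)(O)[C@H](O)C1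
F5 | step 13 | (2S,5S)-2-hydroxy-2-methyl-5-(prop-1-en-2-yl)cyclohexan-1-one | C=C(C)[C@H]1CC[C@](C)(O)C(=O)C1
F6 | step 12 | (1R,2R,3S)-2-{2-[(1R,3R,4S)-3-bromo-4-methyl-4-(triethylsilyloxy)cyclohexyl]prop-2-en-1-yl}-1-ethenyl-3-(prop-1-en-2-yl)cyclopentan-1-ol | C=C[C@]1(O)CC[C@H](C(C)=C)[C@H]1CC(=C)[C@@H]1CC[C@](C)(O[Si](CC)(CC)CC)[C@H](Br)C1
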